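**Retrosynthetic overview**
1. Last bond: C(sp3)–C(sp2) Negishi coupling of a primary alkylzinc (ring, methyl-bearing carbon and quaternary carbon already in place) with an (E)-trisubstituted vinyl iodide made from (4S)-limonene oxide (cleavage, decarbonylation, alkyne, Zr-catalysed carboalumination).
2. Quaternary carbon: Johnson–Claisen rearrangement of an (E)-dienyl carbinol (1,3-chirality transfer from C–O to C–C, new (E)-alkene); the carbinol comes from Felkin addition of a dienyl aluminate to an α-methyl aldehyde.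
3. α-Methyl aldehyde: SN2 inversion of (S)-lactate triflate by a ring-bearing Grignard reagent.
4. Ring side chain and exocyclic methylene: an earlier Johnson–Claisen rearrangement on a cyclohexenylmethanol, delivered trans to the ring methyl.
5. The only ring is formed first, by ring-closing metathesis of a dienone from (4R)-limonene oxide, then gem-dimethylated by cuprate addition.

Assumption: the target is taken exactly as drawn in the SMILES; both limonene 1,2-oxides are bought as cis/trans mixtures, tert-butyl (S)-lactate as such, and but-1-en-3-yne as its commercial xylene solution.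

**Step 1**
Reactants: 1 (4R)-limonene 1,2-oxide (cis/trans mixture)
Product: 3 (3R)-6-oxo-3-(prop-1-en-2-yl)heptanal, via diol 2 (not isolated)
Conditions: H5IO6 (1.1 equiv), THF/H2O 4:1, 0 °C → rt
Reagents that add atoms: water, O
Why: Acid-catalysed epoxide hydrolysis followed by periodate glycol cleavage (Malaprade) opens the ring between the two epoxide carbons and leaves the isopropenyl group and the purchased stereocentre untouched.

**Step 2**
Reactants: 3 (3R)-6-oxo-3-(prop-1-en-2-yl)heptanal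
Product: 4 (5S)-5,6-dimethylhept-6-en-2-one
Conditions: RhCl(PPh3)3 (1.05 equiv), PhCN, 130 °C
Reagents that add atoms: none

Why: Tsuji–Wilkinson decarbonylation turns CH2CHO into CH3 through acyl- and alkyl-rhodium intermediates that do not involve the neighbouring stereocentre (its descriptor changes only because the CIP ranking changes).

**Step 3**
Reactants: 4 (5S)-5,6-dimethylhept-6-en-2-one
Product: 8 (6S)-6,7-dimethylocta-1,7-dien-3-one, via lithium enolate 5 (not isolated), via Mannich base 6 (not isolated), via ammonium iodide 7 (not isolated)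
Conditions: LiN(i-Pr)2, THF, −78 °C; CH2=NMe2+ I−, −78 °C → rt; then MeI, Et2O, rt; then aq NaHCO3/CH2Cl2, rt
Reagents that add atoms: Eschenmoser's salt (N,N-dimethylmethyleneiminium iodide), C=[N+](C)C.[I-]
Why: Kinetic deprotonation at the methyl group, Mannich reaction and elimination of the quaternised amine (α-methylenation) give the vinyl ketone regioselectively without touching the stereocentre.

**Step 4**
Reactants: 8 (6S)-6,7-dimethylocta-1,7-dien-3-one
Product: 9 (4S)-3,4-dimethylcyclohex-2-en-1-one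
Conditions: second-generation Grubbs catalyst (5 mol %), CH2Cl2 (0.01 M), 40 °C
Reagents that add atoms: none

Why: Ring-closing metathesis joins the enone CH to the isopropenyl carbon with loss of ethene and forms the only ring of the target, the allylic stereocentre being a spectator.

**Step 5**
Reactants: 9 (4S)-3,4-dimethylcyclohex-2-en-1-one
Product: 11 (4S)-3,3,4-trimethylcyclohex-1-en-1-yl trifluoromethanesulfonate, via lithium enolate 10 (not isolated)
Conditions: Me2CuLi (from MeLi and CuI, 1.5 equiv), Et2O, 0 °C; then PhNTf2, THF, 0 °C → rt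
Reagents that add atoms: lithium dimethylcuprate, [Li+].C[Cu-]C; N-phenylbis(trifluoromethanesulfonimide), O=S(=O)(N(c1ccccc1)S(=O)(=O)C(F)(F)F)C(F)(F)F
Why: Cuprate 1,4-addition builds the gem-dimethyl carbon (no new stereocentre) and leaves the enolate regiospecifically on the side of that carbon, where O-triflation fixes the double bond.

**Step 6**
Reactants: 11 (4S)-3,3,4-trimethylcyclohex-1-en-1-yl trifluoromethanesulfonate
Product: 12 [(4S)-3,3,4-trimethylcyclohex-1-en-1-yl]methanol
Conditions: Bu3SnCH2OH (1.3 equiv), Pd(PPh3)4 (5 mol %), LiCl (3 equiv), 1,4-dioxane, 100 °C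
Reagents that add atoms: (tributylstannyl)methanol, CCCC[Sn](CCCC)(CCCC)CO
Why: Migita–Kosugi–Stille coupling replaces the triflate by CH2OH with retention of the double-bond position.

**Step 7**
Reactants: 12 [(4S)-3,3,4-trimethylcyclohex-1-en-1-yl]methanol
Product: 14 ethyl 2-[(1S,3S)-2,2,3-trimethyl-6-methylidenecyclohexyl]acetate, via ketene acetal 13 (not isolated)
Conditions: MeC(OEt)3 (7 equiv), EtCO2H (0.1 equiv), 140 °C, EtOH distilled off
Reagents that add atoms: triethyl orthoacetate, CCOC(C)(OCC)OCC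
Why: Johnson–Claisen [3,3]-sigmatropic rearrangement forms the ring C–CH2 bond and the exocyclic methylene together, and the ketene acetal is delivered axially to the ring CH on the face anti to the pseudoaxial methyl of the adjacent CMe2 (ring methyl pseudoequatorial), which sets the new centre (1S) trans to the purchased one.

**Step 8**
Reactants: 14 ethyl 2-[(1S,3S)-2,2,3-trimethyl-6-methylidenecyclohexyl]acetate
Product: 15 2-[(1S,3S)-2,2,3-trimethyl-6-methylidenecyclohexyl]ethan-1-ol
Conditions: LiAlH4, Et2O, 0 °C; aq NaOH work-up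
Reagents that add atoms: none

Why: Hydride reduction of the ester to the primary alcohol leaves alkene and stereocentres untouched.

**Step 9**
Reactants: 15 2-[(1S,3S)-2,2,3-trimethyl-6-methylidenecyclohexyl]ethan-1-ol
Product: 16 (1S,3S)-1-(2-bromoethyl)-2,2,3-trimethyl-6-methylidenecyclohexane
Conditions: CBr4, PPh3, CH2Cl2, 0 °C
Reagents that add atoms: carbon tetrabromide, BrC(Br)(Br)Br
Why: Appel bromination of a primary alcohol proceeds under neutral conditions that spare the exocyclic alkene.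

**Step 10**
Reactants: 17 tert-butyl (2S)-2-hydroxypropanoate (tert-butyl (S)-lactate)
Product: 18 tert-butyl (2S)-2-{[(trifluoromethyl)sulfonyl]oxy}propanoate
Conditions: Tf2O, 2,6-lutidine, CH2Cl2, −78 → 0 °C
Reagents that add atoms: trifluoromethanesulfonic anhydride, O=S(=O)(OS(=O)(=O)C(F)(F)F)C(F)(F)F
Why: O-Sulfonylation activates the lactate hydroxyl without touching the C–O stereocentre.

**Step 11**
Reactants: 16 (1S,3S)-1-(2-bromoethyl)-2,2,3-trimethyl-6-methylidenecyclohexane; 18 tert-butyl (2S)-2-{[(trifluoromethyl)sulfonyl]oxy}propanoate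
Product: 20 tert-butyl (2S)-2-methyl-4-[(1S,3S)-2,2,3-trimethyl-6-methylidenecyclohexyl]butanoate, via Grignard reagent 19 (not isolated)
Conditions: Mg, THF, 40 °C; then added slowly to 18 (1.3 equiv), ZnCl2 (10 mol %), THF, 0 °C
Reagents that add atoms: none

Why: Zinc-catalysed sp3–sp3 cross-coupling of the Grignard reagent with the α-triflyloxy ester is an SN2 displacement with clean inversion, so the lactate centre becomes the (S)-methyl-bearing carbon of the chain.

**Step 12**
Reactants: 20 tert-butyl (2S)-2-methyl-4-[(1S,3S)-2,2,3-trimethyl-6-methylidenecyclohexyl]butanoate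
Product: 21 (2S)-2-methyl-4-[(1S,3S)-2,2,3-trimethyl-6-methylidenecyclohexyl]butanal
Conditions: i-Bu2AlH (1.1 equiv), CH2Cl2, −78 °C; aq potassium sodium tartrate; used at once
Reagents that add atoms: none

Why: Partial ester reduction stops at the tetrahedral aluminate at low temperature and the non-basic work-up avoids epimerising the α-centre.

**Step 13**
Reactants: 21 (2S)-2-methyl-4-[(1S,3S)-2,2,3-trimethyl-6-methylidenecyclohexyl]butanal; 22 but-1-en-3-yne
Product: 25 (3E,5R,6S)-3,6-dimethyl-8-[(1S,3S)-2,2,3-trimethyl-6-methylidenecyclohexyl]octa-1,3-dien-5-ol, via dienylalane 23 (not isolated), via lithium aluminate 24 (not isolated)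
Conditions: 22 (3 equiv), Me3Al, Cp2ZrCl2 (20 mol %), CH2Cl2, 0 °C → rt, volatiles removed; n-BuLi, hexane/THF, −78 °C; then 21, −78 → −40 °C
Reagents that add atoms: trimethylaluminium, C[Al](C)C
Why: Negishi syn-carboalumination fixes the (E)-diene, and Felkin–Anh addition of the alkenyl aluminate to the α-methyl aldehyde gives mainly the (5R)-syn alcohol (about 3:1 expected, minor epimer removed by chromatography).

**Step 14**
Reactants: 25 (3E,5R,6S)-3,6-dimethyl-8-[(1S,3S)-2,2,3-trimethyl-6-methylidenecyclohexyl]octa-1,3-dien-5-ol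
Product: 27 ethyl (3S,4E,6S)-3-ethenyl-3,6-dimethyl-8-[(1S,3S)-2,2,3-trimethyl-6-methylidenecyclohexyl]oct-4-enoate, via ketene acetal 26 (not isolated)
Conditions: MeC(OEt)3 (10 equiv), EtCO2H (0.1 equiv), xylene, 135 °C
Reagents that add atoms: triethyl orthoacetate, CCOC(C)(OCC)OCC
Why: Johnson–Claisen [3,3]-sigmatropic rearrangement through a chair transition state with the branched chain equatorial forms the quaternary C–C bond on the face that carried oxygen, so the (5R)-carbinol and (E)-alkene give the (S)-quaternary centre and the new (E)-disubstituted alkene.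

**Step 15**
Reactants: 27 ethyl (3S,4E,6S)-3-ethenyl-3,6-dimethyl-8-[(1S,3S)-2,2,3-trimethyl-6-methylidenecyclohexyl]oct-4-enoate
Product: 28 (3S,4E,6S)-3-ethenyl-3,6-dimethyl-8-[(1S,3S)-2,2,3-trimethyl-6-methylidenecyclohexyl]oct-4-en-1-ol
Conditions: LiAlH4, Et2O, 0 °C; aq NaOH work-up
Reagents that add atoms: none

Why: Ester reduction to the primary alcohol does not affect the isolated alkenes or any stereocentre.

**Step 16**
Reactants: 28 (3S,4E,6S)-3-ethenyl-3,6-dimethyl-8-[(1S,3S)-2,2,3-trimethyl-6-methylidenecyclohexyl]oct-4-en-1-ol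
Product: 29 (1S,3S)-1-[(3S,4E,6S)-6-ethenyl-8-iodo-3,6-dimethyloct-4-en-1-yl]-2,2,3-trimethyl-6-methylidenecyclohexane
Conditions: I2, PPh3, imidazole, CH2Cl2, 0 °C → rt
Reagents that add atoms: iodine, II
Why: Appel-type iodination of the primary alcohol is neutral and leaves the four alkenes alone.

**Step 17**
Reactants: 30 (4S)-limonene 1,2-oxide (cis/trans mixture)
Product: 32 (3S)-6-oxo-3-(prop-1-en-2-yl)heptanal, via diol 31 (not isolated)
Conditions: H5IO6 (1.1 equiv), THF/H2O 4:1, 0 °C → rt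
Reagents that add atoms: water, O
Why: Same epoxide hydrolysis and periodate glycol cleavage as step 1 in the mirror-image series, carrying the purchased stereocentre through.

**Step 18**
Reactants: 32 (3S)-6-oxo-3-(prop-1-en-2-yl)heptanal
Product: 33 (5R)-5,6-dimethylhept-6-en-2-one
Conditions: RhCl(PPh3)3 (1.05 equiv), PhCN, 130 °C
Reagents that add atoms: none

Why: Tsuji–Wilkinson decarbonylation as in step 2 converts CH2CHO into the methyl group of the (R)-methyl/isopropenyl centre.

**Step 19**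
Reactants: 33 (5R)-5,6-dimethylhept-6-en-2-one
Product: 37 (5R)-5,6-dimethylhept-6-en-1-yne, via lithium enolate 34 (not isolated), via enol phosphate 35 (not isolated), via lithium acetylide 36 (not isolated)
Conditions: LiN(i-Pr)2 (1.05 equiv), THF, −78 °C; ClP(O)(OEt)2, −78 °C → rt; then LiN(i-Pr)2 (2.3 equiv), −78 °C → rt; H2O
Reagents that add atoms: none

Why: Kinetic enol phosphate formation on the methyl side followed by base-induced elimination (Negishi methyl ketone to alkyne conversion) gives the terminal alkyne without touching the remote stereocentre.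

**Step 20**
Reactants: 37 (5R)-5,6-dimethylhept-6-en-1-yne
Product: 39 (1E,5R)-1-iodo-2,5,6-trimethylhepta-1,6-diene, via alkenylalane 38 (not isolated)
Conditions: Me3Al (2 equiv), Cp2ZrCl2 (20 mol %), CH2Cl2, rt; then I2, THF, −30 °C
Reagents that add atoms: trimethylaluminium, C[Al](C)C; iodine, II
Why: Negishi Zr-catalysed carboalumination adds Me and Al syn across the alkyne only (the 1,1-disubstituted alkene is inert), and iodinolysis with retention gives the (E)-vinyl iodide.

**Step 21**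
Reactants: 29 (1S,3S)-1-[(3S,4E,6S)-6-ethenyl-8-iodo-3,6-dimethyloct-4-en-1-yl]-2,2,3-trimethyl-6-methylidenecyclohexane; 39 (1E,5R)-1-iodo-2,5,6-trimethylhepta-1,6-diene
Product: 41 (1S,3S)-1-[(3S,4E,6S,9E,13R)-6-ethenyl-3,6,10,13,14-pentamethylpentadeca-4,9,14-trien-1-yl]-2,2,3-trimethyl-6-methylidenecyclohexane (target), via alkylzinc iodide 40 (not isolated)
Conditions: Zn dust, LiCl, THF, 40 °C; then 39, Pd(PPh3)4 (5 mol %), THF, rt → 40 °C
Reagents that add atoms: none

Why: Zinc insertion into the primary iodide and Negishi sp3–sp2 cross-coupling join the halves with retention of the (E)-vinyl geometry and without touching any stereocentre.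

**Compound list**
1 | (4R)-limonene 1,2-oxide, (4R)-1-methyl-4-(prop-1-en-2-yl)-7-oxabicyclo[4.1.0]heptane, cis/trans mixture | CC12OC1C[C@@H](CC2)C(C)=C | starting material
2 | (4R)-1-methyl-4-(prop-1-en-2-yl)cyclohexane-1,2-diol | CC1(O)C(O)C[C@@H](CC1)C(C)=C | intermediate
3 | (3R)-6-oxo-3-(prop-1-en-2-yl)heptanal | O=CC[C@@H](CCC(C)=O)C(C)=C | intermediate
4 | (5S)-5,6-dimethylhept-6-en-2-one | C[C@@H](CCC(C)=O)C(C)=C | intermediate
5 | lithium (5S)-5,6-dimethylhepta-1,6-dien-2-olate | [Li]OC(=C)CC[C@H](C)C(C)=C | intermediate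
6 | (6S)-1-(dimethylamino)-6,7-dimethyloct-7-en-3-one | CN(C)CCC(=O)CC[C@H](C)C(C)=C | intermediate
7 | (6S)-N,N,N,6,7-pentamethyl-3-oxooct-7-en-1-aminium iodide | C[N+](C)(C)CCC(=O)CC[C@H](C)C(C)=C.[I-] | intermediate
8 | (6S)-6,7-dimethylocta-1,7-dien-3-one | C=CC(=O)CC[C@H](C)C(C)=C | intermediate
9 | (4S)-3,4-dimethylcyclohex-2-en-1-one | O=C1C=C(C)[C@@H](C)CC1 | intermediate
10 | lithium (4S)-3,3,4-trimethylcyclohex-1-en-1-olate | [Li]OC1=CC(C)(C)[C@@H](C)CC1 | intermediate
11 | (4S)-3,3,4-trimethylcyclohex-1-en-1-yl trifluoromethanesulfonate | O=S(=O)(OC1=CC(C)(C)[C@@H](C)CC1)C(F)(F)F | intermediate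
12 | [(4S)-3,3,4-trimethylcyclohex-1-en-1-yl]methanol | OCC1=CC(C)(C)[C@@H](C)CC1 | intermediate
13 | (4S)-1-{[(1-ethoxyethenyl)oxy]methyl}-3,3,4-trimethylcyclohex-1-ene | C=C(OCC)OCC1=CC(C)(C)[C@@H](C)CC1 | intermediate
14 | ethyl 2-[(1S,3S)-2,2,3-trimethyl-6-methylidenecyclohexyl]acetate | CCOC(=O)C[C@H]1C(=C)CC[C@H](C)C1(C)C | intermediate
15 | 2-[(1S,3S)-2,2,3-trimethyl-6-methylidenecyclohexyl]ethan-1-ol | OCC[C@H]1C(=C)CC[C@H](C)C1(C)C | intermediate
16 | (1S,3S)-1-(2-bromoethyl)-2,2,3-trimethyl-6-methylidenecyclohexane | BrCC[C@H]1C(=C)CC[C@H](C)C1(C)C | intermediate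
17 | tert-butyl (2S)-2-hydroxypropanoate | CC(C)(C)OC(=O)[C@H](C)O | starting material
18 | tert-butyl (2S)-2-{[(trifluoromethyl)sulfonyl]oxy}propanoate | CC(C)(C)OC(=O)[C@H](C)OS(=O)(=O)C(F)(F)F | intermediate
19 | bromo{2-[(1S,3S)-2,2,3-trimethyl-6-methylidenecyclohexyl]ethyl}magnesium | Br[Mg]CC[C@H]1C(=C)CC[C@H](C)C1(C)C | intermediate
20 | tert-butyl (2S)-2-methyl-4-[(1S,3S)-2,2,3-trimethyl-6-methylidenecyclohexyl]butanoate | CC(C)(C)OC(=O)[C@@H](C)CC[C@H]1C(=C)CC[C@H](C)C1(C)C | intermediate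
21 | (2S)-2-methyl-4-[(1S,3S)-2,2,3-trimethyl-6-methylidenecyclohexyl]butanal | O=C[C@@H](C)CC[C@H]1C(=C)CC[C@H](C)C1(C)C | intermediate
22 | but-1-en-3-yne | C=CC#C | starting material
23 | dimethyl[(1E)-2-methylbuta-1,3-dien-1-yl]alumane | C=C/C(C)=C/[Al](C)C | intermediate
24 | lithium butyl(dimethyl)[(1E)-2-methylbuta-1,3-dien-1-yl]aluminate | [Li+].CCCC[Al-](C)(C)/C=C(C)/C=C | intermediate
25 | (3E,5R,6S)-3,6-dimethyl-8-[(1S,3S)-2,2,3-trimethyl-6-methylidenecyclohexyl]octa-1,3-dien-5-ol | C=C/C(C)=C/[C@H](O)[C@@H](C)CC[C@H]1C(=C)CC[C@H](C)C1(C)C | intermediate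
26 | (1S,3S)-1-{(3S,4R,5E)-4-[(1-ethoxyethenyl)oxy]-3,6-dimethylocta-5,7-dien-1-yl}-2,2,3-trimethyl-6-methylidenecyclohexane | C=C/C(C)=C/[C@H](OC(=C)OCC)[C@@H](C)CC[C@H]1C(=C)CC[C@H](C)C1(C)C | intermediate
27 | ethyl (3S,4E,6S)-3-ethenyl-3,6-dimethyl-8-[(1S,3S)-2,2,3-trimethyl-6-methylidenecyclohexyl]oct-4-enoate | CCOC(=O)C[C@@](C)(C=C)/C=C/[C@@H](C)CC[C@H]1C(=C)CC[C@H](C)C1(C)C | intermediate
28 | (3S,4E,6S)-3-ethenyl-3,6-dimethyl-8-[(1S,3S)-2,2,3-trimethyl-6-methylidenecyclohexyl]oct-4-en-1-ol | OCC[C@@](C)(C=C)/C=C/[C@@H](C)CC[C@H]1C(=C)CC[C@H](C)C1(C)C | intermediate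
29 | (1S,3S)-1-[(3S,4E,6S)-6-ethenyl-8-iodo-3,6-dimethyloct-4-en-1-yl]-2,2,3-trimethyl-6-methylidenecyclohexane | ICC[C@@](C)(C=C)/C=C/[C@@H](C)CC[C@H]1C(=C)CC[C@H](C)C1(C)C | intermediate
30 | (4S)-limonene 1,2-oxide, (4S)-1-methyl-4-(prop-1-en-2-yl)-7-oxabicyclo[4.1.0]heptane, cis/trans mixture | CC12OC1C[C@H](CC2)C(C)=C | starting material
31 | (4S)-1-methyl-4-(prop-1-en-2-yl)cyclohexane-1,2-diol | CC1(O)C(O)C[C@H](CC1)C(C)=C | intermediate
32 | (3S)-6-oxo-3-(prop-1-en-2-yl)heptanal | O=CC[C@H](CCC(C)=O)C(C)=C | intermediate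
33 | (5R)-5,6-dimethylhept-6-en-2-one | C[C@H](CCC(C)=O)C(C)=C | intermediate
34 | lithium (5R)-5,6-dimethylhepta-1,6-dien-2-olate | [Li]OC(=C)CC[C@@H](C)C(C)=C | intermediate
35 | diethyl (5R)-5,6-dimethylhepta-1,6-dien-2-yl phosphate | CCOP(=O)(OCC)OC(=C)CC[C@@H](C)C(C)=C | intermediate
36 | lithium (5R)-5,6-dimethylhept-6-en-1-yn-1-ide | [Li]C#CCC[C@@H](C)C(C)=C | intermediate
37 | (5R)-5,6-dimethylhept-6-en-1-yne | C#CCC[C@@H](C)C(C)=C | intermediate
38 | dimethyl[(1E,5R)-2,5,6-trimethylhepta-1,6-dien-1-yl]alumane | C[Al](C)/C=C(\C)CC[C@@H](C)C(C)=C | intermediate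
39 | (1E,5R)-1-iodo-2,5,6-trimethylhepta-1,6-diene | I/C=C(\C)CC[C@@H](C)C(C)=C | intermediate
40 | iodo{(3S,4E,6S)-3-ethenyl-3,6-dimethyl-8-[(1S,3S)-2,2,3-trimethyl-6-methylidenecyclohexyl]oct-4-en-1-yl}zinc | I[Zn]CC[C@@](C)(C=C)/C=C/[C@@H](C)CC[C@H]1C(=C)CC[C@H](C)C1(C)C | intermediate
41 | (1S,3S)-1-[(3S,4E,6S,9E,13R)-6-ethenyl-3,6,10,13,14-pentamethylpentadeca-4,9,14-trien-1-yl]-2,2,3-trimethyl-6-methylidenecyclohexane (CNP0293684.2) | C=C[C@@](C)(/C=C/[C@@H](C)CC[C@H]1C(=C)CC[C@H](C)C1(C)C)CC/C=C(\C)CC[C@@H](C)C(=C)C | target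

**Step count**
Total: 21 steps. Longest linear sequence: 16 steps (steps 1–9, 11–16 and 21).

**Steps most likely to fail**

Step 2 (step 18 is its mirror image and carries the same risk): the acyl rhodium hydride of a pent-4-enal can add across the isopropenyl group (hydroacylation to a cyclopentanone) instead of losing CO. The fallback sets out from keto aldehyde 3 and replaces metal-mediated CO extrusion by radical decarboxylation. Chlorite oxidation (NaClO2, NaH2PO4, 2-methylbut-2-ene, t-BuOH/H2O) gives (3R)-6-oxo-3-(prop-1-en-2-yl)heptanoic acid F1. Coupling with 1-hydroxypyridine-2(1H)-thione (DCC, DMAP, CH2Cl2, dark) gives the Barton ester 2-sulfanylidenepyridin-1(2H)-yl (3R)-6-oxo-3-(prop-1-en-2-yl)heptanoate F2. Irradiation with visible light in benzene with t-BuSH traps the primary radical faster than it can rearrange and gives ketone 4, where the route is rejoined.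

Step 7: the rearrangement must form a bond at a ring carbon next to a quaternary centre, so it may be slow, may eliminate, or may give only moderate facial selectivity. The fallback sets out from enone 9 and replaces steps 5–7 by enolate alkylation. Cuprate addition as in step 5 gives lithium enolate 10, which is C-alkylated with ethyl iodoacetate (THF/HMPA, −78 → −20 °C) on the face anti to the pseudoaxial methyl to give ethyl 2-[(1R,3S)-2,2,3-trimethyl-6-oxocyclohexyl]acetate F3. Non-basic Takai–Lombardo methylenation (Zn, CH2Br2, TiCl4, THF, 0 °C) converts the ketone into the exocyclic methylene without epimerising the α-centre and gives ester 14, where the route is rejoined.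

Step 13: Felkin control is weak when the α-substituents are CH2R and CH3, and any (5S)-epimer carried forward ends as the wrong quaternary configuration after step 14. The fallback sets out from aldehyde 21 and sets the carbinol by hydride delivery and SN2 inversion instead of by C–C bond formation. Aluminate 24 is added as before and the crude epimer mixture is oxidised (Dess–Martin periodinane, NaHCO3, CH2Cl2) to (3E,6S)-3,6-dimethyl-8-[(1S,3S)-2,2,3-trimethyl-6-methylidenecyclohexyl]octa-1,3-dien-5-one F4. LiBH(s-Bu)3 (THF, −78 °C) reduces F4 with stronger Felkin control, which for hydride delivery gives (3E,5S,6S)-3,6-dimethyl-8-[(1S,3S)-2,2,3-trimethyl-6-methylidenecyclohexyl]octa-1,3-dien-5-ol F5. Mitsunobu inversion (4-nitrobenzoic acid, PPh3, DIAD, toluene, 0 °C) gives (3E,5R,6S)-3,6-dimethyl-8-[(1S,3S)-2,2,3-trimethyl-6-methylidenecyclohexyl]octa-1,3-dien-5-yl 4-nitrobenzoate F6, and K2CO3/MeOH releases alcohol 25, where the route is rejoined. SN2′ leakage in the Mitsunobu step on this dienyl carbinol is the residual risk.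

**Further compounds**
F1 | step 2 | (3R)-6-oxo-3-(prop-1-en-2-yl)heptanoic acid | OC(=O)C[C@@H](CCC(C)=O)C(C)=C
F2 | step 2 | 2-sulfanylidenepyridin-1(2H)-yl (3R)-6-oxo-3-(prop-1-en-2-yl)heptanoate | O=C(C[C@@H](CCC(C)=O)C(C)=C)ON1C=CC=CC1=S
F3 | step 7 | ethyl 2-[(1R,3S)-2,2,3-trimethyl-6-oxocyclohexyl]acetate | CCOC(=O)C[C@H]1C(=O)CC[C@H](C)C1(C)C
F4 | step 13 | (3E,6S)-3,6-dimethyl-8-[(1S,3S)-2,2,3-trimethyl-6-methylidenecyclohexyl]octa-1,3-dien-5-one | C=C/C(C)=C/C(=O)[C@@H](C)CC[C@H]1C(=C)CC[C@H](C)C1(C)C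
F5 | step 13 | (3E,5S,6S)-3,6-dimethyl-8-[(1S,3S)-2,2,3-trimethyl-6-methylidenecyclohexyl]octa-1,3-dien-5-ol | C=C/C(C)=C/[C@@H](O)[C@@H](C)CC[C@H]1C(=C)CC[C@H](C)C1(C)C
F6 | step 13 | (3E,5R,6S)-3,6-dimethyl-8-[(1S,3S)-2,2,3-trimethyl-6-methylidenecyclohexyl]octa-1,3-dien-5-yl 4-nitrobenzoate | C=C/C(C)=C/[C@H](OC(=O)c1ccc(cc1)[N+](=O)[O-])[C@@H](C)CC[C@H]1C(=C)CC[C@H](C)C1(C)C
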